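## Retrosynthetic overview

- The target is unmasked from its 5,4'-bis(MOM) ether, whose C4 ketone is carried as a 1,3-dithiane; only two deprotections follow the key step.
- Key disconnection: C3–C4 and O1–C8a are cut together. This gives a ring-A 2-aryl-1,3-dithiane (C4 as acyl-anion equivalent, fluorine on the future C8a) and the (R)-oxirane that carries O1, C2, C3 and ring B. Forward, it is a strain-release [3+3] annulation.
- Enabling feature: the strained three-membered O1–C2–C3 oxirane ring with an unsubstituted C3 beside the stereocentre, paired with the C8a–F bond of ring A. That bond sits ortho to the dithiane-bearing C4a and meta to both ring-A oxygens, so the alkoxide released on ring opening is held next to an SNAr-competent carbon.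
- Ring A is dressed from 3-fluoro-5-methoxyphenol by ortho-formylation (C4) and an aromatic Claisen rearrangement to the only free ortho carbon (C6 prenyl). The oxirane stereocentre comes from a catalytic asymmetric ketone reduction.
- Ring order: rings A and B are bought as benzene rings; ring C is the only ring built, in the key step.

Key step: step 9

Assumption: tert-butyl 2-methylbut-3-en-2-yl carbonate is treated as a purchasable reagent, and flavanone numbering (O1, C2, C3, C4, C4a, C5 to C8, C8a; ring A benzo, ring B 4-hydroxyphenyl, ring C pyranone) is used for all intermediates.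

## Route

Step 1
Reactants: 1 3-fluoro-5-methoxyphenol
Product: 3 2-fluoro-6-hydroxy-4-methoxybenzaldehyde, via salicyl alcohol 2 (not isolated)
Conditions: MgCl2, Et3N, (CH2O)n, MeCN, reflux; dilute HCl work-up
Reagents that add atoms: paraformaldehyde (as formaldehyde), C=O
Why: Magnesium-phenoxide-directed ortho-formylation (Casnati–Skattebøl reaction) is ortho-specific, and of the two ortho positions the one para to the methoxy group and flanked by OH and the small fluorine should be the more nucleophilic and less hindered, which places the future C4 between the future 5-oxygen and the fluorine.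

Step 2
Reactants: 3 2-fluoro-6-hydroxy-4-methoxybenzaldehyde
Product: 4 2-(1,3-dithian-2-yl)-3-fluoro-5-methoxyphenol
Conditions: HS(CH2)3SH, BF3·OEt2, CH2Cl2, 0 °C to rt
Reagents that add atoms: propane-1,3-dithiol, SCCCS
Why: Lewis-acid-catalysed dithioacetalisation converts the formyl carbon into a latent acyl anion (Corey–Seebach umpolung) before any acid-sensitive group is present.

Step 3
Reactants: 4 2-(1,3-dithian-2-yl)-3-fluoro-5-methoxyphenol
Product: 5 2-{2-fluoro-4-methoxy-6-[(2-methylbut-3-en-2-yl)oxy]phenyl}-1,3-dithiane
Conditions: Pd(PPh3)4 (5 mol %), tert-butyl 2-methylbut-3-en-2-yl carbonate, THF, 0 °C to rt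
Reagents that add atoms: tert-butyl 2-methylbut-3-en-2-yl carbonate, CC(C)(C)OC(=O)OC(C)(C)C=C
Why: Decarboxylative Tsuji–Trost O-allylation, in which zerovalent palladium ionises the tertiary carbonate to a 1,1-dimethylallyl palladium cation and tert-butoxide, and the phenoxide should attack the more substituted allyl terminus under kinetic control to give the tertiary aryl ether.

Step 4
Reactants: 5 2-{2-fluoro-4-methoxy-6-[(2-methylbut-3-en-2-yl)oxy]phenyl}-1,3-dithiane
Product: 7 2-(1,3-dithian-2-yl)-3-fluoro-5-methoxy-6-(3-methylbut-2-en-1-yl)phenol, via dienone 6 (not isolated)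
Conditions: N,N-diethylaniline, 120 °C
Reagents that add atoms: none
Why: Aromatic Claisen rearrangement ([3,3]-sigmatropic shift) of the aryl 1,1-dimethylallyl ether can deliver the allyl unit, now as a normal prenyl group, only to the single hydrogen-bearing ortho carbon between the two oxygens (the future C6), after which the dienone tautomerises to the phenol.

Step 5
Reactants: 7 2-(1,3-dithian-2-yl)-3-fluoro-5-methoxy-6-(3-methylbut-2-en-1-yl)phenol
Product: 8 2-[6-fluoro-4-methoxy-2-(methoxymethoxy)-3-(3-methylbut-2-en-1-yl)phenyl]-1,3-dithiane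
Conditions: NaH, MOMCl, DMF, 0 °C
Reagents that add atoms: chloromethyl methyl ether, COCCl
Why: Williamson-type O-alkylation of the sodium phenoxide with the highly reactive MOMCl, under a base too weak to deprotonate the dithiane C–H.

Step 6
Reactants: 9 2-chloro-1-(4-hydroxyphenyl)ethan-1-one
Product: 10 2-chloro-1-[4-(methoxymethoxy)phenyl]ethan-1-one
Conditions: MOMCl, i-Pr2NEt, CH2Cl2, 0 °C
Reagents that add atoms: chloromethyl methyl ether, COCCl
Why: O-alkylation of the acidic para-acylphenol under amine base at low temperature, where MOMCl should react far faster than the α-chloro ketone.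

Step 7
Reactants: 10 2-chloro-1-[4-(methoxymethoxy)phenyl]ethan-1-one
Product: 11 (1R)-2-chloro-1-[4-(methoxymethoxy)phenyl]ethan-1-ol
Conditions: (R)-Me-CBS, that is (3aR)-1-methyl-3,3-diphenyltetrahydro-1H,3H-pyrrolo[1,2-c][1,3,2]oxazaborole (10 mol %), BH3·SMe2, THF, 0 °C; MeOH quench, aqueous work-up
Reagents that add atoms: none
Why: Corey–Bakshi–Shibata reduction, in which the oxazaborolidine-bound borane delivers hydride to one ketone face with the aryl group as the large substituent, so the (R)-carbinol centre (the future C2) is set by the catalyst in the sense established for aryl chloromethyl ketones.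

Step 8
Reactants: 11 (1R)-2-chloro-1-[4-(methoxymethoxy)phenyl]ethan-1-ol
Product: 12 (2R)-2-[4-(methoxymethoxy)phenyl]oxirane
Conditions: NaOH (2 M aq.), THF, 0 °C to rt; filtration through basic alumina
Reagents that add atoms: none
Why: Intramolecular Williamson etherification (3-exo-tet) closes the oxirane at the CH2Cl carbon, so the carbinol stereocentre is not a reacting centre and its configuration is retained.

Step 9
Reactants: 8 2-[6-fluoro-4-methoxy-2-(methoxymethoxy)-3-(3-methylbut-2-en-1-yl)phenyl]-1,3-dithiane; 12 (2R)-2-[4-(methoxymethoxy)phenyl]oxirane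
Product: 15 (2S)-7-methoxy-5-(methoxymethoxy)-2-[4-(methoxymethoxy)phenyl]-6-(3-methylbut-2-en-1-yl)-2,3-dihydrospiro[chromene-4,2'-[1,3]dithiane], via lithiodithiane 13 (not isolated), via lithium alkoxide 14 (not isolated)
Conditions: n-BuLi, THF, −78 to −30 °C; then 12, DMPU, −78 to 0 °C; then KOt-Bu (0.2 equiv), 18-crown-6 (0.2 equiv), 60 °C
Reagents that add atoms: none
Why: n-BuLi removes the dithiane C–H (the most acidic proton of 8), and the sulfur-stabilised carbanion 13, an acyl-anion equivalent for C4 (Corey–Seebach umpolung), opens oxirane 12 by SN2 attack at its unsubstituted CH2 carbon, so release of the three-ring strain drives formation of the C3–C4 bond and unveils the C2 alkoxide 14. After potassium exchange in THF/DMPU this alkoxide adds to C8a, the fluorine-bearing carbon ortho to C4a, and loss of fluoride from the Meisenheimer intermediate (stabilised inductively by the two meta oxygen substituents) forms the O1–C8a bond; the closest known reaction types are the dithiane–epoxide alkylation and the alkoxide SNAr closure of 3-(2-fluoroaryl)propanols to chromans. Ring C is the only ring closed, in a 6-exo-trig mode at the aromatic carbon, helped by the gem-disubstitution at C4. No stereocentre is created: C2 is never a reacting centre, so the configuration of 12 is transferred unchanged, and the descriptor changes from R to S only because the CIP ranking of the aryl and CH2 substituents is exchanged. The step needs terminal rather than benzylic epoxide opening, secured by the hindered tertiary carbanion and lithium-sequestering DMPU; displacement of F rather than the other ortho substituent OMOM, secured by the far better nucleofugality of fluoride in SNAr; and no erosion at C2, secured by keeping C4 as a thioketal so that neither retro-aldol nor E1cB ring opening is possible.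

Step 10
Reactants: 15 (2S)-7-methoxy-5-(methoxymethoxy)-2-[4-(methoxymethoxy)phenyl]-6-(3-methylbut-2-en-1-yl)-2,3-dihydrospiro[chromene-4,2'-[1,3]dithiane]
Product: 16 (2S)-7-methoxy-5-(methoxymethoxy)-2-[4-(methoxymethoxy)phenyl]-6-(3-methylbut-2-en-1-yl)-2,3-dihydro-4H-chromen-4-one
Conditions: MeI, CaCO3, MeCN/H2O (9:1), 45 °C
Reagents that add atoms: water, O
Why: Alkylative hydrolysis of the dithioketal (S-methylation, thionium formation, addition of water) is close to neutral and should leave the prenyl alkene, both MOM ethers and the C2 stereocentre untouched.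

Step 11
Reactants: 16 (2S)-7-methoxy-5-(methoxymethoxy)-2-[4-(methoxymethoxy)phenyl]-6-(3-methylbut-2-en-1-yl)-2,3-dihydro-4H-chromen-4-one
Product: 17 (2S)-5-hydroxy-2-(4-hydroxyphenyl)-7-methoxy-6-(3-methylbut-2-en-1-yl)-2,3-dihydro-4H-chromen-4-one
Conditions: HCl (1.25 M in MeOH), 40 °C
Reagents that add atoms: none
Why: Acid-catalysed transacetalisation transfers both MOM groups to methanol under mild conditions, in which flavanones should be configurationally stable (ring opening to the chalcone is base-promoted) and the prenyl group is not expected to cyclise onto the 5-OH.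

## Compound list

1 | 3-fluoro-5-methoxyphenol | COc1cc(O)cc(F)c1 | starting material
2 | 3-fluoro-2-(hydroxymethyl)-5-methoxyphenol (formed as its magnesium salt) | COc1cc(O)c(CO)c(F)c1 | intermediate
3 | 2-fluoro-6-hydroxy-4-methoxybenzaldehyde | COc1cc(O)c(C=O)c(F)c1 | intermediate
4 | 2-(1,3-dithian-2-yl)-3-fluoro-5-methoxyphenol | COc1cc(O)c(C2SCCCS2)c(F)c1 | intermediate
5 | 2-{2-fluoro-4-methoxy-6-[(2-methylbut-3-en-2-yl)oxy]phenyl}-1,3-dithiane | COc1cc(OC(C)(C)C=C)c(C2SCCCS2)c(F)c1 | intermediate
6 | 2-(1,3-dithian-2-yl)-3-fluoro-5-methoxy-6-(3-methylbut-2-en-1-yl)cyclohexa-2,4-dien-1-one (transient, racemic at C6) | COC1=CC(F)=C(C2SCCCS2)C(=O)C1CC=C(C)C | intermediate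
7 | 2-(1,3-dithian-2-yl)-3-fluoro-5-methoxy-6-(3-methylbut-2-en-1-yl)phenol | COc1cc(F)c(C2SCCCS2)c(O)c1CC=C(C)C | intermediate
8 | 2-[6-fluoro-4-methoxy-2-(methoxymethoxy)-3-(3-methylbut-2-en-1-yl)phenyl]-1,3-dithiane | COCOc1c(CC=C(C)C)c(OC)cc(F)c1C1SCCCS1 | intermediate
9 | 2-chloro-1-(4-hydroxyphenyl)ethan-1-one | O=C(CCl)c1ccc(O)cc1 | starting material
10 | 2-chloro-1-[4-(methoxymethoxy)phenyl]ethan-1-one | COCOc1ccc(cc1)C(=O)CCl | intermediate
11 | (1R)-2-chloro-1-[4-(methoxymethoxy)phenyl]ethan-1-ol | COCOc1ccc(cc1)[C@@H](O)CCl | intermediate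
12 | (2R)-2-[4-(methoxymethoxy)phenyl]oxirane | COCOc1ccc(cc1)[C@@H]1CO1 | intermediate
13 | 2-lithio-2-[6-fluoro-4-methoxy-2-(methoxymethoxy)-3-(3-methylbut-2-en-1-yl)phenyl]-1,3-dithiane | [Li]C1(SCCCS1)c1c(F)cc(OC)c(CC=C(C)C)c1OCOC | intermediate
14 | lithium (1S)-2-{2-[6-fluoro-4-methoxy-2-(methoxymethoxy)-3-(3-methylbut-2-en-1-yl)phenyl]-1,3-dithian-2-yl}-1-[4-(methoxymethoxy)phenyl]ethan-1-olate | [Li]O[C@@H](CC1(SCCCS1)c1c(F)cc(OC)c(CC=C(C)C)c1OCOC)c1ccc(OCOC)cc1 | intermediate
15 | (2S)-7-methoxy-5-(methoxymethoxy)-2-[4-(methoxymethoxy)phenyl]-6-(3-methylbut-2-en-1-yl)-2,3-dihydrospiro[chromene-4,2'-[1,3]dithiane] | COc1cc2c(c(OCOC)c1CC=C(C)C)C1(SCCCS1)C[C@@H](c1ccc(OCOC)cc1)O2 | intermediate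
16 | (2S)-7-methoxy-5-(methoxymethoxy)-2-[4-(methoxymethoxy)phenyl]-6-(3-methylbut-2-en-1-yl)-2,3-dihydro-4H-chromen-4-one | COc1cc2c(c(OCOC)c1CC=C(C)C)C(=O)C[C@@H](c1ccc(OCOC)cc1)O2 | intermediate
17 | (2S)-5-hydroxy-2-(4-hydroxyphenyl)-7-methoxy-6-(3-methylbut-2-en-1-yl)-2,3-dihydro-4H-chromen-4-one | COc1cc2c(c(O)c1CC=C(C)C)C(=O)C[C@@H](c1ccc(O)cc1)O2 | target

## Step count and risks

Total steps: 11. Longest linear sequence: 8 (steps 1 to 5, then 9 to 11); the oxirane branch (steps 6 to 8) joins at step 9.

Steps most likely to fail: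

1. Step 9 (key step). Ring closure at the electron-rich C–F carbon may be slow or incomplete. The base may move the prenyl double bond into conjugation. n-BuLi may metalate the ring C–H between F and OMe and lead to aryne-type decomposition. Fallback, setting out from 8 and 12: only the epoxide opening would be run (n-BuLi, THF/DMPU, −78 to 0 °C, aqueous NH4Cl quench) to isolate (1S)-2-{2-[6-fluoro-4-methoxy-2-(methoxymethoxy)-3-(3-methylbut-2-en-1-yl)phenyl]-1,3-dithian-2-yl}-1-[4-(methoxymethoxy)phenyl]ethan-1-ol F1. Alkylative hydrolysis of the dithiane (MeI, CaCO3, aqueous MeCN) would then give the β-hydroxy ketone (3S)-1-[6-fluoro-4-methoxy-2-(methoxymethoxy)-3-(3-methylbut-2-en-1-yl)phenyl]-3-hydroxy-3-[4-(methoxymethoxy)phenyl]propan-1-one F2, in which the fluoride is ortho to a carbonyl group. A carbonyl-activated intramolecular SNAr under mild base (Cs2CO3, MeCN, rt) would close ring C and return to the route at compound 16.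

2. Step 3. The phenoxide may attack the less substituted allyl terminus and give the linear prenyl ether, or turnover may be slow through sulfur coordination to palladium and the hindrance of the ortho dithianyl group. Fallback, setting out from 4: copper-catalysed propargylic etherification with 3-chloro-3-methylbut-1-yne (CuCl2·2H2O, DBU, MeCN, 0 °C) would give 2-{2-fluoro-4-methoxy-6-[(2-methylbut-3-yn-2-yl)oxy]phenyl}-1,3-dithiane F3. Hydrozirconation of the terminal alkyne with Cp2Zr(H)Cl followed by protonolysis with water would reduce it to the vinyl group and return to the route at compound 5; this is chosen because the thioketal would poison a palladium hydrogenation catalyst.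

3. Step 1. Regioselectivity between the two ortho positions of the phenol may be poor, with formylation on the methoxy side. Fallback, setting out from 1: O-methylation (MeI, K2CO3, acetone) would give the symmetric 1-fluoro-3,5-dimethoxybenzene F4. Vilsmeier–Haack formylation (POCl3, DMF) at the less hindered position, para to one methoxy group and flanked by F and OMe, would give 2-fluoro-4,6-dimethoxybenzaldehyde F5. Chelation-controlled mono-demethylation of the methoxy group ortho to the formyl group (BCl3, CH2Cl2, −78 to 0 °C) would return to the route at compound 3.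

Further compounds
F1 | step 9 | (1S)-2-{2-[6-fluoro-4-methoxy-2-(methoxymethoxy)-3-(3-methylbut-2-en-1-yl)phenyl]-1,3-dithian-2-yl}-1-[4-(methoxymethoxy)phenyl]ethan-1-ol | COCOc1ccc(cc1)[C@@H](O)CC1(SCCCS1)c1c(F)cc(OC)c(CC=C(C)C)c1OCOC
F2 | step 9 | (3S)-1-[6-fluoro-4-methoxy-2-(methoxymethoxy)-3-(3-methylbut-2-en-1-yl)phenyl]-3-hydroxy-3-[4-(methoxymethoxy)phenyl]propan-1-one | COCOc1ccc(cc1)[C@@H](O)CC(=O)c1c(F)cc(OC)c(CC=C(C)C)c1OCOC
F3 | step 3 | 2-{2-fluoro-4-methoxy-6-[(2-methylbut-3-yn-2-yl)oxy]phenyl}-1,3-dithiane | COc1cc(OC(C)(C)C#C)c(C2SCCCS2)c(F)c1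
F4 | step 1 | 1-fluoro-3,5-dimethoxybenzene | COc1cc(OC)cc(F)c1
F5 | step 1 | 2-fluoro-4,6-dimethoxybenzaldehyde | COc1cc(OC)c(C=O)c(F)c1
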